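The route rests on disconnecting the bond between ring carbon C6 and benzylic C1' and on reading the hydroquinone ring (C1–OH flanked by C2–CH3 and C6, C4–OH para) as reduced 2-methyl-1,4-benzoquinone. In one operation, BF3-mediated union of this quinone with the fully functionalised (2E)-allylstannane should add the chain to the unhindered C4 carbonyl, shift it by a [3,3] rearrangement to C6 (C2 is blocked by methyl) and aromatise, giving the unprotected hydroquinone with the E-C2'=C3' alkene. The stannane is assembled from geranyl acetate by allylic oxidation, asymmetric allylation, cross-metathesis and a catalytic asymmetric vinylogous aldol reaction.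

Key step: step 14

Remark: ring atoms are numbered C1 (OH between methyl and chain), C2 (CH3), C3, C4 (OH), C5, C6 (chain) and chain atoms C1'–C16' from the benzylic carbon; the target is read as (2'E,5'S,6'E,10'E,12'R); the facial sense of the catalysts in steps 3 and 9 is assumed from the accepted models; metal, silicon and tin alkoxides that are only hydrolysed at work-up are not numbered.

Step 1
Reactants: 1 geranyl acetate [(2E)-3,7-dimethylocta-2,6-dien-1-yl acetate]
Product: 2 (2E,6E)-8-hydroxy-3,7-dimethylocta-2,6-dien-1-yl acetate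
Conditions: SeO2 (0.1 equiv), t-BuOOH (3 equiv), salicylic acid (0.1 equiv), CH2Cl2, rt
Reagents that add atoms: selenium dioxide, O=[Se]=O (oxygen donor, turned over); tert-butyl hydroperoxide, CC(C)(C)OO
Why: Catalytic SeO2 allylic oxidation (ene reaction then [2,3]-shift) should attack the electron-rich distal trisubstituted alkene at its E-methyl group, the C2=C3 alkene being deactivated by the allylic acetate, and give the E-allylic alcohol.

Step 2
Reactants: 2 (2E,6E)-8-hydroxy-3,7-dimethylocta-2,6-dien-1-yl acetate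
Product: 3 (2E,6E)-3,7-dimethyl-8-oxoocta-2,6-dien-1-yl acetate
Conditions: MnO2 (activated, excess), CH2Cl2, rt
Reagents that add atoms: none
Why: MnO2 oxidation of a primary allylic alcohol should stop at the enal without touching the acetate or the alkene geometry, and any aldehyde already formed in step 1 converges here.

Step 3
Reactants: 3 (2E,6E)-3,7-dimethyl-8-oxoocta-2,6-dien-1-yl acetate
Product: 4 (2E,6E,8R)-8-hydroxy-3,7-dimethylundeca-2,6,10-trien-1-yl acetate
Conditions: (R)-BINOL (20 mol%), Ti(OiPr)4 (10 mol%), 4 Å MS, allylSnBu3 (1.5 equiv), CH2Cl2, −20 °C; aq. NaHCO3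
Reagents that add atoms: allyltributylstannane, C=CC[Sn](CCCC)(CCCC)CCCC
Why: Keck asymmetric allylation of an α-methyl enal is 1,2-selective and the (R)-BINOL–titanium Lewis acid should deliver the allyl group to the Re face of the aldehyde (O > C7 > H), setting the 8R carbinol (C12' of the target) while the acetate is inert.

Step 4
Reactants: 4 (2E,6E,8R)-8-hydroxy-3,7-dimethylundeca-2,6,10-trien-1-yl acetate
Product: 5 (2E,6E,8R)-8-hydroxy-3,7,11-trimethyldodeca-2,6,10-trien-1-yl acetate
Conditions: second-generation Grubbs catalyst RuCl2(=CHPh)(H2IMes)(PCy3) (3 mol%), 2-methyl-2-butene/CH2Cl2, 40 °C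
Reagents that add atoms: 2-methyl-2-butene, CC=C(C)C
Why: Olefin cross-metathesis should engage only the monosubstituted terminal alkene, the trisubstituted alkenes being spectators, and excess 2-methyl-2-butene drives it to the prenyl terminus with loss of propene.

Step 5
Reactants: 5 (2E,6E,8R)-8-hydroxy-3,7,11-trimethyldodeca-2,6,10-trien-1-yl acetate
Product: 6 (2E,6E,8R)-8-[(tert-butyldimethylsilyl)oxy]-3,7,11-trimethyldodeca-2,6,10-trien-1-yl acetate
Conditions: TBSCl, imidazole, DMF, rt
Reagents that add atoms: tert-butyldimethylsilyl chloride, CC(C)(C)[Si](C)(C)Cl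
Why: Standard imidazole-promoted silylation protects the only free hydroxyl as an ether that should survive every later step up to the final fluoride treatment.

Step 6
Reactants: 6 (2E,6E,8R)-8-[(tert-butyldimethylsilyl)oxy]-3,7,11-trimethyldodeca-2,6,10-trien-1-yl acetate
Product: 7 (2E,6E,8R)-8-[(tert-butyldimethylsilyl)oxy]-3,7,11-trimethyldodeca-2,6,10-trien-1-ol
Conditions: K2CO3 (0.2 equiv), MeOH, 0 °C to rt
Reagents that add atoms: none
Why: Base-catalysed transesterification removes the primary allylic acetate as methyl acetate while the hindered secondary silyl ether is stable to methanolic carbonate.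

Step 7
Reactants: 7 (2E,6E,8R)-8-[(tert-butyldimethylsilyl)oxy]-3,7,11-trimethyldodeca-2,6,10-trien-1-ol
Product: 8 (2E,6E,8R)-8-[(tert-butyldimethylsilyl)oxy]-3,7,11-trimethyldodeca-2,6,10-trienal
Conditions: MnO2 (activated, excess), CH2Cl2, rt
Reagents that add atoms: none
Why: MnO2 oxidation of the primary allylic alcohol should give the E-enal under neutral conditions that do not isomerise the C2=C3 alkene.

Step 8
Reactants: 9 ethyl 3-methylbut-2-enoate
Product: 10 (1Z)-1-[(tert-butyldimethylsilyl)oxy]-1-ethoxy-3-methylbuta-1,3-diene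
Conditions: LiN(iPr)2 (LDA), THF, −78 °C; TBSCl, DMPU, −78 °C to rt
Reagents that add atoms: tert-butyldimethylsilyl chloride, CC(C)(C)[Si](C)(C)Cl
Why: Kinetic γ-deprotonation of the senecioate and O-silylation of the extended enolate is the standard preparation of this silyl dienol ether, whose ketene-acetal geometry is inconsequential for the next step.

Step 9
Reactants: 8 (2E,6E,8R)-8-[(tert-butyldimethylsilyl)oxy]-3,7,11-trimethyldodeca-2,6,10-trienal; 10 (1Z)-1-[(tert-butyldimethylsilyl)oxy]-1-ethoxy-3-methylbuta-1,3-diene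
Product: 11 ethyl (2E,5S,6E,10E,12R)-12-[(tert-butyldimethylsilyl)oxy]-5-hydroxy-3,7,11,15-tetramethylhexadeca-2,6,10,14-tetraenoate
Conditions: SiCl4 (1.1 equiv), Denmark (S,S)-binaphthyldiamine-derived bisphosphoramide (5 mol%), iPr2NEt (10 mol%), CH2Cl2, −78 °C; sat. aq. NaHCO3
Reagents that add atoms: none
Why: In this Lewis-base-catalysed vinylogous Mukaiyama aldol reaction the dienol ether should attack through its unhindered γ-CH2 terminus to give the E-enoate, and the bisphosphoramide-bound chlorosilyl cation should direct it to the Si face of the aldehyde (O > C6' > H), setting 5S under catalyst control (the enantiomeric catalyst would be used if the facial sense proved opposite).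

Step 10
Reactants: 11 ethyl (2E,5S,6E,10E,12R)-12-[(tert-butyldimethylsilyl)oxy]-5-hydroxy-3,7,11,15-tetramethylhexadeca-2,6,10,14-tetraenoate
Product: 12 (2E,5S,6E,10E,12R)-12-[(tert-butyldimethylsilyl)oxy]-3,7,11,15-tetramethylhexadeca-2,6,10,14-tetraene-1,5-diol
Conditions: iBu2AlH (3.3 equiv), CH2Cl2, −78 °C; aq. Rochelle salt
Reagents that add atoms: none
Why: iBu2AlH reduces the conjugated ester 1,2-selectively to the primary allylic alcohol without touching the silyl ether, the alkenes or the C5 stereocentre.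

Step 11
Reactants: 12 (2E,5S,6E,10E,12R)-12-[(tert-butyldimethylsilyl)oxy]-3,7,11,15-tetramethylhexadeca-2,6,10,14-tetraene-1,5-diol
Product: 14 (2E,5S,6E,10E,12R)-12-[(tert-butyldimethylsilyl)oxy]-1-chloro-3,7,11,15-tetramethylhexadeca-2,6,10,14-tetraen-5-ol, via allylic mesylate 13 (not isolated)
Conditions: MsCl (1.05 equiv), 2,4,6-collidine, LiCl (excess), DMF, −20 to 0 °C
Reagents that add atoms: methanesulfonyl chloride, CS(=O)(=O)Cl (in intermediate 13 only); lithium chloride, [Li+].[Cl-]
Why: Under these mesylation–chloride displacement conditions the less hindered primary allylic hydroxyl should be sulfonylated in preference to the secondary one and then displaced by chloride in an SN2 reaction, without allylic transposition or loss of E geometry.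

Step 12
Reactants: 14 (2E,5S,6E,10E,12R)-12-[(tert-butyldimethylsilyl)oxy]-1-chloro-3,7,11,15-tetramethylhexadeca-2,6,10,14-tetraen-5-ol
Product: 15 (2E,5S,6E,10E,12R)-12-[(tert-butyldimethylsilyl)oxy]-3,7,11,15-tetramethyl-1-(tributylstannyl)hexadeca-2,6,10,14-tetraen-5-ol
Conditions: Bu3SnH, LiN(iPr)2 (LDA), THF, 0 °C (gives Bu3SnLi, 2.3 equiv); then 14, −78 °C; H2O
Reagents that add atoms: tributylstannane, CCCC[SnH](CCCC)CCCC (used as its lithium derivative Bu3SnLi, [Li][Sn](CCCC)(CCCC)CCCC)
Why: The soft stannyl anion displaces the primary allylic chloride in an SN2 reaction with retention of the E alkene, the first equivalent being consumed harmlessly by the free hydroxyl, which also keeps an ester out of contact with the stannyllithium.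

Step 13
Reactants: 15 (2E,5S,6E,10E,12R)-12-[(tert-butyldimethylsilyl)oxy]-3,7,11,15-tetramethyl-1-(tributylstannyl)hexadeca-2,6,10,14-tetraen-5-ol
Product: 16 (2E,5S,6E,10E,12R)-12-[(tert-butyldimethylsilyl)oxy]-3,7,11,15-tetramethyl-1-(tributylstannyl)hexadeca-2,6,10,14-tetraen-5-yl acetate
Conditions: Ac2O, pyridine, DMAP (cat.), CH2Cl2, 0 °C to rt
Reagents that add atoms: acetic anhydride, CC(=O)OC(C)=O
Why: DMAP-catalysed O-acetylation under buffered basic conditions leaves the acid-sensitive allylstannane intact and does not touch the C5 configuration.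

Step 14
Reactants: 16 (2E,5S,6E,10E,12R)-12-[(tert-butyldimethylsilyl)oxy]-3,7,11,15-tetramethyl-1-(tributylstannyl)hexadeca-2,6,10,14-tetraen-5-yl acetate; 17 2-methyl-1,4-benzoquinone
Product: 20 (2E,5S,6E,10E,12R)-12-[(tert-butyldimethylsilyl)oxy]-1-(2,5-dihydroxy-3-methylphenyl)-3,7,11,15-tetramethylhexadeca-2,6,10,14-tetraen-5-yl acetate, via quinol adduct 18 (not isolated), via dienone tautomer 19 (not isolated)
Conditions: 17 (2 equiv), BF3·OEt2 (3 equiv), CH2Cl2, −78 °C; add 16; −78 to −30 °C; aq. NaHCO3/Na2S2O4 work-up under argon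
Reagents that add atoms: none
Why: This is the Lewis-acid-mediated allylation of a quinone by an allylstannane, the reaction type used to attach polyprenyl chains to quinone nuclei: BF3 activates 17, the stannane attacks the C4 carbonyl through its γ-carbon C3' with loss of the stannyl group (SE2') to give quinol 18, and a suprafacial [3,3] shift across C4–C5=C6 returns the allyl unit with a second transposition, forming the C1'–C6 bond and dienone 19, which enolises to the hydroquinone. No ring is closed and no lasting stereocentre is made; the transient centres at ring C4 and C3' of 18 are erased. Regioselectivity is needed twice and rests on the C2 methyl group: it shields the C1 carbonyl so that addition should go to the unhindered and more Lewis-basic C4 carbonyl, and of the two [3,3] termini reachable from C4 only C6 bears a hydrogen and can aromatise, while a shift to the methyl-bearing C2 is a reversible dead end. The E geometry of C2'=C3' has to be re-formed in the [3,3] step and should follow from a chair-like transition state with the C4' chain pseudo-equatorial. Chemoselectivity over the allylic acetate, the silyl ether and the other trisubstituted alkenes is secured by the low temperature and by the stannane being the only strongly nucleophilic alkene, and excess quinone with a dithionite work-up keeps the product at the hydroquinone level.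

Step 15
Reactants: 20 (2E,5S,6E,10E,12R)-12-[(tert-butyldimethylsilyl)oxy]-1-(2,5-dihydroxy-3-methylphenyl)-3,7,11,15-tetramethylhexadeca-2,6,10,14-tetraen-5-yl acetate
Product: 21 (2E,5S,6E,10E,12R)-1-(2,5-dihydroxy-3-methylphenyl)-12-hydroxy-3,7,11,15-tetramethylhexadeca-2,6,10,14-tetraen-5-yl acetate
Conditions: HF·pyridine, pyridine, THF, 0 °C to rt, argon
Reagents that add atoms: none
Why: Buffered HF·pyridine cleaves the secondary silyl ether without base, so the acetate should neither migrate nor hydrolyse and the air-sensitive hydroquinone is not oxidised or cyclised onto the C2'=C3' alkene.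

Compound list
1 | geranyl acetate, (2E)-3,7-dimethylocta-2,6-dien-1-yl acetate | CC(=O)OC/C=C(\C)CCC=C(C)C | starting material
2 | (2E,6E)-8-hydroxy-3,7-dimethylocta-2,6-dien-1-yl acetate | CC(=O)OC/C=C(\C)CC/C=C(\C)CO | intermediate
3 | (2E,6E)-3,7-dimethyl-8-oxoocta-2,6-dien-1-yl acetate | CC(=O)OC/C=C(\C)CC/C=C(\C)C=O | intermediate
4 | (2E,6E,8R)-8-hydroxy-3,7-dimethylundeca-2,6,10-trien-1-yl acetate | CC(=O)OC/C=C(\C)CC/C=C(\C)[C@H](O)CC=C | intermediate
5 | (2E,6E,8R)-8-hydroxy-3,7,11-trimethyldodeca-2,6,10-trien-1-yl acetate | CC(=O)OC/C=C(\C)CC/C=C(\C)[C@H](O)CC=C(C)C | intermediate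
6 | (2E,6E,8R)-8-[(tert-butyldimethylsilyl)oxy]-3,7,11-trimethyldodeca-2,6,10-trien-1-yl acetate | CC(=O)OC/C=C(\C)CC/C=C(\C)[C@H](O[Si](C)(C)C(C)(C)C)CC=C(C)C | intermediate
7 | (2E,6E,8R)-8-[(tert-butyldimethylsilyl)oxy]-3,7,11-trimethyldodeca-2,6,10-trien-1-ol | OC/C=C(\C)CC/C=C(\C)[C@H](O[Si](C)(C)C(C)(C)C)CC=C(C)C | intermediate
8 | (2E,6E,8R)-8-[(tert-butyldimethylsilyl)oxy]-3,7,11-trimethyldodeca-2,6,10-trienal | O=C/C=C(\C)CC/C=C(\C)[C@H](O[Si](C)(C)C(C)(C)C)CC=C(C)C | intermediate
9 | ethyl 3-methylbut-2-enoate | CCOC(=O)C=C(C)C | starting material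
10 | (1Z)-1-[(tert-butyldimethylsilyl)oxy]-1-ethoxy-3-methylbuta-1,3-diene | CCO/C(O[Si](C)(C)C(C)(C)C)=C/C(C)=C | intermediate
11 | ethyl (2E,5S,6E,10E,12R)-12-[(tert-butyldimethylsilyl)oxy]-5-hydroxy-3,7,11,15-tetramethylhexadeca-2,6,10,14-tetraenoate | CCOC(=O)/C=C(\C)C[C@H](O)/C=C(\C)CC/C=C(\C)[C@H](O[Si](C)(C)C(C)(C)C)CC=C(C)C | intermediate
12 | (2E,5S,6E,10E,12R)-12-[(tert-butyldimethylsilyl)oxy]-3,7,11,15-tetramethylhexadeca-2,6,10,14-tetraene-1,5-diol | OC/C=C(\C)C[C@H](O)/C=C(\C)CC/C=C(\C)[C@H](O[Si](C)(C)C(C)(C)C)CC=C(C)C | intermediate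
13 | (2E,5S,6E,10E,12R)-12-[(tert-butyldimethylsilyl)oxy]-5-hydroxy-3,7,11,15-tetramethylhexadeca-2,6,10,14-tetraen-1-yl methanesulfonate (not isolated) | CS(=O)(=O)OC/C=C(\C)C[C@H](O)/C=C(\C)CC/C=C(\C)[C@H](O[Si](C)(C)C(C)(C)C)CC=C(C)C | intermediate
14 | (2E,5S,6E,10E,12R)-12-[(tert-butyldimethylsilyl)oxy]-1-chloro-3,7,11,15-tetramethylhexadeca-2,6,10,14-tetraen-5-ol | ClC/C=C(\C)C[C@H](O)/C=C(\C)CC/C=C(\C)[C@H](O[Si](C)(C)C(C)(C)C)CC=C(C)C | intermediate
15 | (2E,5S,6E,10E,12R)-12-[(tert-butyldimethylsilyl)oxy]-3,7,11,15-tetramethyl-1-(tributylstannyl)hexadeca-2,6,10,14-tetraen-5-ol | CCCC[Sn](CCCC)(CCCC)C/C=C(\C)C[C@H](O)/C=C(\C)CC/C=C(\C)[C@H](O[Si](C)(C)C(C)(C)C)CC=C(C)C | intermediate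
16 | (2E,5S,6E,10E,12R)-12-[(tert-butyldimethylsilyl)oxy]-3,7,11,15-tetramethyl-1-(tributylstannyl)hexadeca-2,6,10,14-tetraen-5-yl acetate | CCCC[Sn](CCCC)(CCCC)C/C=C(\C)C[C@H](OC(C)=O)/C=C(\C)CC/C=C(\C)[C@H](O[Si](C)(C)C(C)(C)C)CC=C(C)C | intermediate
17 | 2-methyl-1,4-benzoquinone | CC1=CC(=O)C=CC1=O | starting material
18 | 4-[(5S,6E,10E,12R)-5-acetoxy-12-[(tert-butyldimethylsilyl)oxy]-3,7,11,15-tetramethylhexadeca-1,6,10,14-tetraen-3-yl]-4-hydroxy-2-methylcyclohexa-2,5-dien-1-one, mixture of epimers at ring C4 and C3' (not isolated) | CC1=CC(O)(C=CC1=O)C(C)(C=C)C[C@H](OC(C)=O)/C=C(\C)CC/C=C(\C)[C@H](O[Si](C)(C)C(C)(C)C)CC=C(C)C | intermediate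
19 | 6-[(2E,5S,6E,10E,12R)-5-acetoxy-12-[(tert-butyldimethylsilyl)oxy]-3,7,11,15-tetramethylhexadeca-2,6,10,14-tetraen-1-yl]-4-hydroxy-2-methylcyclohexa-2,4-dien-1-one, either configuration at ring C6 (not isolated) | CC1=CC(O)=CC(C/C=C(\C)C[C@H](OC(C)=O)/C=C(\C)CC/C=C(\C)[C@H](O[Si](C)(C)C(C)(C)C)CC=C(C)C)C1=O | intermediate
20 | (2E,5S,6E,10E,12R)-12-[(tert-butyldimethylsilyl)oxy]-1-(2,5-dihydroxy-3-methylphenyl)-3,7,11,15-tetramethylhexadeca-2,6,10,14-tetraen-5-yl acetate | CC(=O)O[C@H](/C=C(\C)CC/C=C(\C)[C@H](O[Si](C)(C)C(C)(C)C)CC=C(C)C)C/C(C)=C/Cc1cc(O)cc(C)c1O | intermediate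
21 | (2E,5S,6E,10E,12R)-1-(2,5-dihydroxy-3-methylphenyl)-12-hydroxy-3,7,11,15-tetramethylhexadeca-2,6,10,14-tetraen-5-yl acetate | CC(=O)O[C@H](/C=C(\C)CC/C=C(\C)[C@H](O)CC=C(C)C)C/C(C)=C/Cc1cc(O)cc(C)c1O | target

Total step count: 15. Longest linear sequence: 14 steps (steps 1–7 and 9–15; step 8 is a one-step side branch).

Steps most likely to fail

1. Step 14. The stannane may add to the hindered C1 carbonyl instead of C4, which would place the chain at C3 or C5. The E geometry of C2'=C3' may erode if the shift proceeds through an ion pair. BF3 may also cause protodestannylation or chroman closure of the product. Fallback (sets out from 14, returns at 21): 14 would be acetylated (Ac2O, pyridine, DMAP) to (2E,5S,6E,10E,12R)-12-[(tert-butyldimethylsilyl)oxy]-1-chloro-3,7,11,15-tetramethylhexadeca-2,6,10,14-tetraen-5-yl acetate F1. Separately, commercial 2-bromo-6-methylphenol would be oxidised with Fremy's salt K2NO(SO3)2 to 2-bromo-6-methyl-1,4-benzoquinone F2, reduced with Na2S2O4 to 2-bromo-6-methylbenzene-1,4-diol F3 and silylated (TIPSOTf, 2,6-lutidine) to 2-bromo-6-methyl-1,4-bis[(triisopropylsilyl)oxy]benzene F4. Bromine–lithium exchange of F4 (t-BuLi, Et2O, −78 °C), conversion into the lithium diarylcuprate (CuBr·SMe2) and SN2 alkylation with F1 at −78 to −20 °C would give the tris-silylated coupling product F5. In F5 the ring position is fixed by the former bromine and the E alkene is never broken. Global desilylation (HF·pyridine, THF) would give 21 directly.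

2. Step 9. Addition to the β,β-disubstituted enal may be sluggish, and the facial selectivity or the γ-selectivity may be insufficient. Fallback (sets out from 8 and 10, returns at 11): an uncatalysed vinylogous Mukaiyama aldol reaction (BF3·OEt2, CH2Cl2, −78 °C) would give the C5-epimeric mixture of ethyl (2E,6E,10E,12R)-12-[(tert-butyldimethylsilyl)oxy]-5-hydroxy-3,7,11,15-tetramethylhexadeca-2,6,10,14-tetraenoate F6. Dess–Martin oxidation would give ethyl (2E,6E,10E,12R)-12-[(tert-butyldimethylsilyl)oxy]-3,7,11,15-tetramethyl-5-oxohexadeca-2,6,10,14-tetraenoate F7. Corey–Bakshi–Shibata reduction of F7 with (R)-2-methyl-CBS-oxazaborolidine and BH3·SMe2 (alkenyl as the large group) would set 5S under reagent control and return 11.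

3. Step 11. Discrimination between the primary and the secondary allylic hydroxyl may be incomplete, leading to bis-sulfonylation and to elimination or substitution at C5. Fallback (sets out from 12, returns at 16): selective silylation of the primary hydroxyl (TESCl, imidazole, −40 °C) would give (2E,5S,6E,10E,12R)-12-[(tert-butyldimethylsilyl)oxy]-3,7,11,15-tetramethyl-1-[(triethylsilyl)oxy]hexadeca-2,6,10,14-tetraen-5-ol F8. Acetylation (Ac2O, pyridine, DMAP) would give its C5 acetate F9. Selective removal of the primary triethylsilyl ether (PPTS, MeOH, 0 °C) would give (2E,5S,6E,10E,12R)-12-[(tert-butyldimethylsilyl)oxy]-1-hydroxy-3,7,11,15-tetramethylhexadeca-2,6,10,14-tetraen-5-yl acetate F10. CBr4/PPh3 would convert F10 into the allylic bromide (2E,5S,6E,10E,12R)-1-bromo-12-[(tert-butyldimethylsilyl)oxy]-3,7,11,15-tetramethylhexadeca-2,6,10,14-tetraen-5-yl acetate F11. Inverse addition of Bu3SnLi (1.05 equiv, THF, −78 °C) to F11 would displace the bromide faster than it attacks the acetate and give 16.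

Further compounds
F1 | step 14 | (2E,5S,6E,10E,12R)-12-[(tert-butyldimethylsilyl)oxy]-1-chloro-3,7,11,15-tetramethylhexadeca-2,6,10,14-tetraen-5-yl acetate | ClC/C=C(\C)C[C@H](OC(C)=O)/C=C(\C)CC/C=C(\C)[C@H](O[Si](C)(C)C(C)(C)C)CC=C(C)C
F2 | step 14 | 2-bromo-6-methyl-1,4-benzoquinone | CC1=CC(=O)C=C(Br)C1=O
F3 | step 14 | 2-bromo-6-methylbenzene-1,4-diol | Cc1cc(O)cc(Br)c1O
F4 | step 14 | 2-bromo-6-methyl-1,4-bis[(triisopropylsilyl)oxy]benzene | Cc1cc(O[Si](C(C)C)(C(C)C)C(C)C)cc(Br)c1O[Si](C(C)C)(C(C)C)C(C)C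
F5 | step 14 | (2E,5S,6E,10E,12R)-12-[(tert-butyldimethylsilyl)oxy]-3,7,11,15-tetramethyl-1-{3-methyl-2,5-bis[(triisopropylsilyl)oxy]phenyl}hexadeca-2,6,10,14-tetraen-5-yl acetate | CC(=O)O[C@H](/C=C(\C)CC/C=C(\C)[C@H](O[Si](C)(C)C(C)(C)C)CC=C(C)C)C/C(C)=C/Cc1cc(O[Si](C(C)C)(C(C)C)C(C)C)cc(C)c1O[Si](C(C)C)(C(C)C)C(C)C
F6 | step 9 | ethyl (2E,6E,10E,12R)-12-[(tert-butyldimethylsilyl)oxy]-5-hydroxy-3,7,11,15-tetramethylhexadeca-2,6,10,14-tetraenoate, mixture of C5 epimers | CCOC(=O)/C=C(\C)CC(O)/C=C(\C)CC/C=C(\C)[C@H](O[Si](C)(C)C(C)(C)C)CC=C(C)C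
F7 | step 9 | ethyl (2E,6E,10E,12R)-12-[(tert-butyldimethylsilyl)oxy]-3,7,11,15-tetramethyl-5-oxohexadeca-2,6,10,14-tetraenoate | CCOC(=O)/C=C(\C)CC(=O)/C=C(\C)CC/C=C(\C)[C@H](O[Si](C)(C)C(C)(C)C)CC=C(C)C
F8 | step 11 | (2E,5S,6E,10E,12R)-12-[(tert-butyldimethylsilyl)oxy]-3,7,11,15-tetramethyl-1-[(triethylsilyl)oxy]hexadeca-2,6,10,14-tetraen-5-ol | CC[Si](CC)(CC)OC/C=C(\C)C[C@H](O)/C=C(\C)CC/C=C(\C)[C@H](O[Si](C)(C)C(C)(C)C)CC=C(C)C
F9 | step 11 | (2E,5S,6E,10E,12R)-12-[(tert-butyldimethylsilyl)oxy]-3,7,11,15-tetramethyl-1-[(triethylsilyl)oxy]hexadeca-2,6,10,14-tetraen-5-yl acetate | CC[Si](CC)(CC)OC/C=C(\C)C[C@H](OC(C)=O)/C=C(\C)CC/C=C(\C)[C@H](O[Si](C)(C)C(C)(C)C)CC=C(C)C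
F10 | step 11 | (2E,5S,6E,10E,12R)-12-[(tert-butyldimethylsilyl)oxy]-1-hydroxy-3,7,11,15-tetramethylhexadeca-2,6,10,14-tetraen-5-yl acetate | OC/C=C(\C)C[C@H](OC(C)=O)/C=C(\C)CC/C=C(\C)[C@H](O[Si](C)(C)C(C)(C)C)CC=C(C)C
F11 | step 11 | (2E,5S,6E,10E,12R)-1-bromo-12-[(tert-butyldimethylsilyl)oxy]-3,7,11,15-tetramethylhexadeca-2,6,10,14-tetraen-5-yl acetate | BrC/C=C(\C)C[C@H](OC(C)=O)/C=C(\C)CC/C=C(\C)[C@H](O[Si](C)(C)C(C)(C)C)CC=C(C)C
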